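**Plan**

1. Locants: C1 is the aryl-bearing CH of the tetralin, C2 and C3 are the two CH(CH2OH) carbons, C4 is the ring CH2, and C4a–C8a is the fused arene (6,8-OMe, 7-OH).
2. Enabling feature: C1 is doubly benzylic. It lies para to the free OH of the pendant ring and ortho/para to the 8- and 6-OMe groups of the fused ring, so it can act as a formyl-cation equivalent that is arylated twice. Both arenes are symmetric syringyl units, each with only one kind of productive carbon.
3. Cuts: first pendant aryl–C1 and C1–C8a (target → 2,6-dimethoxyphenol + open-chain acetal diol 11). Then C1–C2 (→ trimethyl orthoformate + (R)-β-benzylbutyrolactone 7). Then C3–C4 as an alkene (→ syringaldehyde + dimethyl succinate).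
4. Forward: Stobbe chain assembly, a temporary lactone ring for control at C2, and reductive opening. One acid-triggered cascade follows, in which a transient tetrahydrofuran forms, the phenol is joined to C1, the tetrahydrofuran opens and ring B closes. The cascade gives the unprotected target.
5. Stereochemistry: C3 comes from Rh-catalysed asymmetric hydrogenation. C2 is relayed from C3 by anti attack on the lactone ketene acetal. C1 is relayed from C2 by a chair-like closure that places the aryl group trans.

Key step: step 8

Assumption: the hand of the bisphosphine in step 3 is taken as the one that delivers the (R)-acid. If the sense of induction is the opposite, the mirror-image ligand is used.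

**Step 1**
Reactants: 1 syringaldehyde (4-hydroxy-3,5-dimethoxybenzaldehyde)
Product: 2 4-(benzyloxy)-3,5-dimethoxybenzaldehyde
Conditions: BnBr, K2CO3, DMF, 60 °C
Reagents that add atoms: benzyl bromide BrCc1ccccc1
Why: Williamson ether synthesis; the phenol is masked because a phenoxide would deactivate the aldehyde in step 2 and quench the enolate in step 5.

**Step 2**
Reactants: 2 4-(benzyloxy)-3,5-dimethoxybenzaldehyde; 3 dimethyl succinate
Product: 4 (E)-4-[4-(benzyloxy)-3,5-dimethoxyphenyl]-3-(methoxycarbonyl)but-3-enoic acid
Conditions: NaOMe, MeOH, reflux; then aq. HCl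
Reagents that add atoms: none
Why: Stobbe condensation; the succinate enolate adds to the aldehyde, the alkoxide lactonises on the distal ester, and E1cB opening of the paraconic ester should give the (E)-alkylidene half-ester with acid and ester already differentiated for step 4.

**Step 3**
Reactants: 4 (E)-half-ester
Product: 5 (R)-4-[4-(benzyloxy)-3,5-dimethoxyphenyl]-3-(methoxycarbonyl)butanoic acid
Conditions: [Rh(cod)((S,S)-Et-DuPhos)]OTf (0.5 mol %), H2 (6 bar), NaOMe (10 mol %), MeOH, rt
Reagents that add atoms: none
Why: Rh(I)–bisphosphine asymmetric hydrogenation of an itaconate-type half-ester; carboxylate chelation to rhodium and the C2-symmetric ligand fix the face of H2 delivery and set C3 (R), and the benzyl ether is inert to the homogeneous catalyst.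

**Step 4**
Reactants: 5 (R)-half-ester
Product: 7 (R)-4-[4-(benzyloxy)-3,5-dimethoxybenzyl]dihydrofuran-2(3H)-one, via hydroxy acid 6 (not isolated)
Conditions: KOH (1 equiv), EtOH; CaCl2, NaBH4, −10 °C → rt; then 3 M HCl, rt
Reagents that add atoms: none
Why: Chemoselective borohydride reduction; Ca(BH4)2 reduces the ester but not the carboxylate salt, acidification lactonises the γ-hydroxy acid, and C3 is not touched.

**Step 5**
Reactants: 7 (R)-β-benzylbutyrolactone
Product: 9 (3S,4R)-4-[4-(benzyloxy)-3,5-dimethoxybenzyl]-3-(dimethoxymethyl)dihydrofuran-2(3H)-one, via ketene silyl acetal 8 (not isolated)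
Conditions: LDA, THF, −78 °C; TMSCl, −78 → 0 °C; volatiles removed; HC(OMe)3, TMSOTf (10 mol %), CH2Cl2, −78 °C; pyridine quench
Reagents that add atoms: trimethyl orthoformate COC(OC)OC; chlorotrimethylsilane C[Si](C)(C)Cl (its silyl group is in 8 only)
Why: Mukaiyama-type alkylation of a ketene silyl acetal by the dimethoxycarbenium ion (orthoester variant); the electrophile approaches planar C2 anti to the C3 benzyl group, so the trans lactone should result, and C1 enters at the aldehyde oxidation level in a masked, non-enolisable form.

**Step 6**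
Reactants: 9 trans acetal lactone
Product: 10 (2R,3R)-2-[4-(benzyloxy)-3,5-dimethoxybenzyl]-3-(dimethoxymethyl)butane-1,4-diol
Conditions: LiAlH4, THF, 0 °C → rt; H2O/15 % NaOH/H2O work-up
Reagents that add atoms: none
Why: Hydride reduction of a lactone to the 1,4-diol; acetal and benzyl ether are inert, the basic work-up keeps the acetal, and removing the carbonyl next to C2 blocks later loss of methanol to a conjugated methoxymethylene lactone.

**Step 7**
Reactants: 10 benzyl-protected acetal diol
Product: 11 (2R,3R)-2-(4-hydroxy-3,5-dimethoxybenzyl)-3-(dimethoxymethyl)butane-1,4-diol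
Conditions: H2 (1 atm), 10 % Pd/C, EtOAc–EtOH, rt
Reagents that add atoms: none
Why: Hydrogenolysis of an aryl benzyl ether under neutral conditions; any partial transacetalisation by the C3 hydroxymethyl group would be harmless, because it leads to the first intermediate of the next step.

**Step 8**
Reactants: 11 acetal diol; 12 2,6-dimethoxyphenol (syringol)
Product: 15 (+)-lyoniresinol (1S,2R,3R; target), via cyclic methyl acetal 13 (not isolated), via 5,5'-dimethoxylariciresinol 14 (not isolated)
Conditions: 12 (5 equiv), TfOH (10 mol %), HFIP (0.02 M in 11), 0 °C → rt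
Reagents that add atoms: none
Why: Acid ionises the dimethyl acetal, the hydroxyl of the C3 hydroxymethyl group closes on C1 (5-exo-trig) to give 13, and the derived cyclic oxocarbenium ion is attacked by the carbon of 12 para to OH in a Friedel–Crafts C-arylation that forms the aryl–C1 bond and gives the 2-aryltetrahydrofuran 14. Because C1 of 14 is para to a free phenol, its benzylic C1–O bond re-ionises to a protonated p-quinone methide, which the tethered syringyl ring attacks through a carbon ortho to one OMe and para to the other (6-exo-trig at the methide carbon), closing ring B and releasing the C3 hydroxymethyl group. The closest known reaction types are the acid-promoted C-arylation of lactol ethers by electron-rich phenols and the acid isomerisation of 2-aryl-4-benzyltetrahydrofuran lignans to aryltetralins; if the tethered ring attacks first, the resulting 1-alkoxytetralin re-ionises at the same carbon (stabilised by the 6- and 8-OMe groups) and is arylated by 12, so both orders converge on 15. C1 is the only new stereocentre and is controlled by C2: a chair-like transition state with the C2 and C3 hydroxymethyl groups and the aryl group equatorial (or, in the other order, attack anti to the C2 substituent) should give the 1,2-trans (1S) isomer whatever the C1 configuration of 14. The step needs para rather than C3 attack on 12, which the unhindered para carbon and the reversibility of alkylation by so stabilised a cation should secure, and cross- rather than self-arylation, which excess 12 and dilution should secure. Ring closure poses no regiochemical choice because the two free positions of the tethered ring are equivalent.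

**Compound list**

1 | syringaldehyde | COc1cc(C=O)cc(OC)c1O | starting material
2 | 4-(benzyloxy)-3,5-dimethoxybenzaldehyde | COc1cc(C=O)cc(OC)c1OCc1ccccc1 | intermediate
3 | dimethyl succinate | COC(=O)CCC(=O)OC | starting material
4 | (E)-4-[4-(benzyloxy)-3,5-dimethoxyphenyl]-3-(methoxycarbonyl)but-3-enoic acid | COC(=O)/C(CC(=O)O)=C/c1cc(OC)c(OCc2ccccc2)c(OC)c1 | intermediate
5 | (R)-4-[4-(benzyloxy)-3,5-dimethoxyphenyl]-3-(methoxycarbonyl)butanoic acid | COC(=O)[C@H](Cc1cc(OC)c(OCc2ccccc2)c(OC)c1)CC(=O)O | intermediate
6 | (R)-4-[4-(benzyloxy)-3,5-dimethoxyphenyl]-3-(hydroxymethyl)butanoic acid | OC[C@H](Cc1cc(OC)c(OCc2ccccc2)c(OC)c1)CC(=O)O | intermediate (not isolated)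
7 | (R)-4-[4-(benzyloxy)-3,5-dimethoxybenzyl]dihydrofuran-2(3H)-one | O=C1C[C@@H](Cc2cc(OC)c(OCc3ccccc3)c(OC)c2)CO1 | intermediate
8 | {[(3R)-3-[4-(benzyloxy)-3,5-dimethoxybenzyl]-2,3-dihydrofuran-5-yl]oxy}trimethylsilane | C[Si](C)(C)OC1=C[C@@H](Cc2cc(OC)c(OCc3ccccc3)c(OC)c2)CO1 | intermediate (not isolated)
9 | (3S,4R)-4-[4-(benzyloxy)-3,5-dimethoxybenzyl]-3-(dimethoxymethyl)dihydrofuran-2(3H)-one | O=C1OC[C@H](Cc2cc(OC)c(OCc3ccccc3)c(OC)c2)[C@H]1C(OC)OC | intermediate
10 | (2R,3R)-2-[4-(benzyloxy)-3,5-dimethoxybenzyl]-3-(dimethoxymethyl)butane-1,4-diol | COC(OC)[C@@H](CO)[C@H](CO)Cc1cc(OC)c(OCc2ccccc2)c(OC)c1 | intermediate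
11 | (2R,3R)-2-(4-hydroxy-3,5-dimethoxybenzyl)-3-(dimethoxymethyl)butane-1,4-diol | COC(OC)[C@@H](CO)[C@H](CO)Cc1cc(OC)c(O)c(OC)c1 | intermediate
12 | 2,6-dimethoxyphenol (syringol) | COc1cccc(OC)c1O | starting material
13 | [(3R,4R)-4-(4-hydroxy-3,5-dimethoxybenzyl)-2-methoxytetrahydrofuran-3-yl]methanol (anomers) | COC1OC[C@H](Cc2cc(OC)c(O)c(OC)c2)[C@@H]1CO | intermediate (not isolated)
14 | (2S,3R,4R)-5,5'-dimethoxylariciresinol: 2-(4-hydroxy-3,5-dimethoxyphenyl)-3-(hydroxymethyl)-4-(4-hydroxy-3,5-dimethoxybenzyl)tetrahydrofuran | COc1cc(cc(OC)c1O)[C@H]1OC[C@H](Cc2cc(OC)c(O)c(OC)c2)[C@@H]1CO | intermediate (not isolated)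
15 | (+)-lyoniresinol, (1S,2R,3R)-1-(4-hydroxy-3,5-dimethoxyphenyl)-2,3-bis(hydroxymethyl)-6,8-dimethoxy-1,2,3,4-tetrahydronaphthalen-7-ol | COc1cc([C@H]2c3c(cc(OC)c(O)c3OC)C[C@@H](CO)[C@@H]2CO)cc(OC)c1O | target

**Step count**

Total steps: 8. Longest linear sequence: 8 (from 1).

**Steps most likely to fail**

**Step 8.** Three processes could go wrong.
- The cation may attack C3 of 12 (ortho/para to its OMe groups) instead of the para carbon.
- Intermolecular attack by the tethered ring of a second molecule may compete with attack by 12.
- Proton loss from the oxocarbenium ion to an enol ether before arylation would erode the C2 configuration.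

The fallback sets out from 10 and replaces the electrophilic arylation by a regiospecific organometallic addition, followed by a separate ring closure. Mild hydrolysis of the acetal (AcOH–H2O–THF, rt) should give (3R,4R)-4-[4-(benzyloxy)-3,5-dimethoxybenzyl]-3-(hydroxymethyl)tetrahydrofuran-2-ol F1. Commercial 4-bromo-2,6-dimethoxyphenol is benzylated (BnBr, K2CO3, DMF) to 2-(benzyloxy)-5-bromo-1,3-dimethoxybenzene F2. Magnesium in THF then converts it into [4-(benzyloxy)-3,5-dimethoxyphenyl]magnesium bromide F3. Excess F3 adds to the open hydroxy-aldehyde form of F1 (THF, −20 °C → rt) and makes the same aryl–C1 bond, giving the benzylic alcohol triol F4 as C1 epimers. TFA in CH2Cl2 at 0 °C ionises the benzylic alcohol and closes ring B trans to C2, giving di-O-benzyl-lyoniresinol F5. Hydrogenolysis (H2, Pd/C, EtOAc–EtOH) comes back to the route at 15.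

**Step 5.** Three processes could go wrong.
- C-silylation may compete with O-silylation of the enolate.
- The product may lose methanol to a methoxymethylene lactone, which erases C2.
- The dimethoxycarbenium ion may attack the electron-rich ring in a Friedel–Crafts sense.

The fallback sets out from 7 and replaces kinetic anti attack by thermodynamic control. Claisen formylation (NaH, HCO2Me, THF, 0 °C → rt) should give the (R)-α-(hydroxymethylene) lactone F6. Acetalisation (HC(OMe)3, MeOH, cat. p-TsOH, rt) proceeds with reversible loss and re-addition of methanol, so C2 equilibrates toward the less crowded trans isomer. The fallback comes back to the route at 9.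

**Step 3.** Facial discrimination may be insufficient, or turnover slow, with the hindered, electron-rich trisubstituted alkene. The fallback sets out from 4 and replaces catalysis by resolution. Hydrogenation with an achiral catalyst ([Rh(cod)(dppb)]BF4, H2, MeOH) gives the racemic half-ester F7. Crystallisation with 1-phenylethylamine (the enantiomer whose salt with the (R)-half-ester is the less soluble one, chosen by trial) gives the diastereomerically pure ammonium salt F8. Acidification comes back to the route at 5.

**Further compounds**

F1 | step 8 | (3R,4R)-4-[4-(benzyloxy)-3,5-dimethoxybenzyl]-3-(hydroxymethyl)tetrahydrofuran-2-ol | OC1OC[C@H](Cc2cc(OC)c(OCc3ccccc3)c(OC)c2)[C@@H]1CO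
F2 | step 8 | 2-(benzyloxy)-5-bromo-1,3-dimethoxybenzene | COc1cc(Br)cc(OC)c1OCc1ccccc1
F3 | step 8 | [4-(benzyloxy)-3,5-dimethoxyphenyl]magnesium bromide | COc1cc([Mg]Br)cc(OC)c1OCc1ccccc1
F4 | step 8 | (2R,3R)-2-[4-(benzyloxy)-3,5-dimethoxybenzyl]-3-{[4-(benzyloxy)-3,5-dimethoxyphenyl](hydroxy)methyl}butane-1,4-diol | OC(c1cc(OC)c(OCc2ccccc2)c(OC)c1)[C@@H](CO)[C@H](CO)Cc1cc(OC)c(OCc2ccccc2)c(OC)c1
F5 | step 8 | di-O-benzyl-lyoniresinol | COc1cc([C@H]2c3c(cc(OC)c(OCc4ccccc4)c3OC)C[C@@H](CO)[C@@H]2CO)cc(OC)c1OCc1ccccc1
F6 | step 5 | (R)-4-[4-(benzyloxy)-3,5-dimethoxybenzyl]-3-(hydroxymethylene)dihydrofuran-2(3H)-one | O=C1OC[C@H](Cc2cc(OC)c(OCc3ccccc3)c(OC)c2)C1=CO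
F7 | step 3 | racemic 4-[4-(benzyloxy)-3,5-dimethoxyphenyl]-3-(methoxycarbonyl)butanoic acid | COC(=O)C(Cc1cc(OC)c(OCc2ccccc2)c(OC)c1)CC(=O)O
F8 | step 3 | 1-phenylethylammonium salt of the (R)-half-ester (the amine, a single enantiomer, is drawn without its configuration) | COC(=O)[C@H](Cc1cc(OC)c(OCc2ccccc2)c(OC)c1)CC(=O)[O-].CC([NH3+])c1ccccc1
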